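**Plan**

1. The target is 7''-O-prenylamentoflavone: two apigenin units joined C3'–C8'' (unit 1: locants 2–8 and 1'–6'; unit 2: 2''–8'' and 1'''–6'''). The retrosynthesis cuts, in this order, the pivalate esters, the O7''–CH2 prenyl ether, the benzyl ethers and finally the C3'–C8'' biaryl bond, which leads back to two differently masked molecules of apigenin.
2. The biaryl bond is made by dehydrogenative phenol–arene cross-coupling of two C–H bonds, with no halogen or boron on either carbon. This is possible because C3' is ortho to the free phenolic O4' on ring B of unit 1 (its para carbon C1' is blocked), and C8'' is the CH of the phloroglucinol-type ring A of unit 2 that lies between the O-bearing carbons C7'' and C8a'' and para to O5''.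
3. Helpers: a 7-O-pivalate switches off ring A of unit 1; three benzyl ethers make ring A of unit 2 the only electron-rich CH donor and screen C6''. They are removed in steps 7 and 5.
4. Forward order: apigenin is masked in two ways (steps 1, 2), the halves are joined (3), the 4'-OH is capped (4), the benzyl ethers are removed (5), the most acidic hydroxyl, 7''-OH, is prenylated (6), and the pivalates are cleaved (7). All six rings come ready-made from apigenin; none is formed.
5. Stereochemistry: the target has no stereocentre and no double bond that needs control, so nothing has to be set.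

Key step: step 3

Remark: the C3'–C8'' axis carries no descriptor in the target and is treated as configurationally undefined; the prenyl group is introduced as the unrearranged primary allylic ether.

**Route**

Step 1
Reactants: 1 apigenin
Product: 2 apigenin 7-O-pivalate
Conditions: t-BuOK (1.0 equiv), DMF, 0 °C; then PivCl (1.0 equiv), 0 °C
Reagents that add atoms: pivaloyl chloride, CC(C)(C)C(Cl)=O
Why: One equivalent of base should give the monophenoxide of the most acidic hydroxyl (7-OH, a vinylogous carboxylic acid para to C4=O), which is O-acylated by the acid chloride (regioselective phenoxide O-acylation), leaving the chelated 5-OH and the less acidic 4'-OH free.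

Step 2
Reactants: 1 apigenin
Product: 3 5,7,4'-tri-O-benzylapigenin
Conditions: BnBr (4 equiv), K2CO3 (4 equiv), DMF, 80 °C
Reagents that add atoms: benzyl bromide, BrCc1ccccc1
Why: Williamson ether synthesis, in which excess benzyl bromide and heat in DMF should alkylate the hydrogen-bonded 5-OH as well, as is usual in the exhaustive O-alkylation of 5,7,4'-trihydroxyflavones.

Step 3
Reactants: 2 apigenin 7-O-pivalate, 3 5,7,4'-tri-O-benzylapigenin
Product: 5 5'',7'',4'''-tri-O-benzyl-7-O-pivaloylamentoflavone, via cyclohexadienone tautomer 4 (not isolated)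
Conditions: constant-current electrolysis (undivided cell, boron-doped diamond anode, Pt cathode, about 2 F per mol of 2), Et3NMe O3SOMe, (CF3)2CHOH–CH2Cl2, 25 °C; 3 in threefold excess (excess recovered)
Reagents that add atoms: none
Why: Proposed new method: anodic oxidation in (CF3)2CHOH takes one electron and one proton from the only free, non-chelated phenol present (4'-OH of 2) and gives a phenoxyl radical with spin density on C3'/C5', which is attacked by the most electron-rich CH of 3, C8 of ring A (between the O-bearing carbons C7 and C8a and para to O5); loss of a second electron and a proton gives dienone 4, which tautomerises to the 2-hydroxybiaryl 5, while protons are reduced to H2 at the cathode. The closest known reaction type is the dehydrogenative phenol–arene cross-coupling of simple phenols with 1,3,5- or 1,2,4-trialkoxybenzenes in fluorinated alcohols (anodic, or with iron or hypervalent-iodine oxidants), which has not been shown with a flavone ring A as the arene or a 4'-hydroxyflavone as the phenol. No ring is closed and no stereocentre remains (4 is a transient racemate). Cross-coupling rather than homo-coupling is needed and is secured by the division of roles: 2 holds the only oxidisable hydroxyl and its own ring A is switched off by the 7-pivalate and the chelated C4 carbonyl, whereas 3 has no free hydroxyl, offers a tris-alkoxy ring A and is used in excess. Site selectivity is secured on ring B because the para carbon C1' is substituted, so that only the two equivalent ortho carbons can lead to a rearomatised product, and on 3 because C6 lies between two benzyloxy groups while C8 is the carbon at which 5,7-dialkoxyflavones take halogen electrophiles and ring B of 3 is deactivated by the pyranone. A second coupling at C5' of 5 is held back by the excess of 3 and by limiting the charge passed.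

Step 4
Reactants: 5 5'',7'',4'''-tri-O-benzyl-7-O-pivaloylamentoflavone
Product: 6 5'',7'',4'''-tri-O-benzyl-4',7-di-O-pivaloylamentoflavone
Conditions: PivCl (1.3 equiv), Et3N, DMAP (cat.), CH2Cl2, 0 °C to rt
Reagents that add atoms: pivaloyl chloride, CC(C)(C)C(Cl)=O
Why: DMAP-catalysed O-acylation of the only non-chelated phenol (4'-OH) should leave the 5-OH that is hydrogen-bonded to C4=O, so that this hydroxyl cannot compete in step 6.

Step 5
Reactants: 6 5'',7'',4'''-tri-O-benzyl-4',7-di-O-pivaloylamentoflavone
Product: 7 4',7-di-O-pivaloylamentoflavone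
Conditions: H2 (1 atm), 10% Pd/C, THF–MeOH, rt
Reagents that add atoms: none
Why: Catalytic hydrogenolysis of the three aryl benzyl ethers, under which aryl pivalates and the C2=C3 bonds of the two chromone rings should not be reduced at one atmosphere and room temperature.

Step 6
Reactants: 7 4',7-di-O-pivaloylamentoflavone
Product: 8 7''-O-prenyl-4',7-di-O-pivaloylamentoflavone
Conditions: prenyl bromide (1.05 equiv), K2CO3 (1.0 equiv), DMF, 0 °C to rt
Reagents that add atoms: prenyl bromide (1-bromo-3-methylbut-2-ene), CC(C)=CCBr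
Why: Williamson etherification under acidity control: of the four hydroxyls of 7 the 7''-OH (para to C4''=O) is the most acidic, the two 5-hydroxyls are chelated and the 4'''-OH is a weaker acid, so one equivalent of carbonate and of the allylic bromide should alkylate O7'' as in the 7-O-monoalkylation of apigenin-type flavones, and SN2 attack at the primary carbon keeps the prenyl group unrearranged.

Step 7
Reactants: 8 7''-O-prenyl-4',7-di-O-pivaloylamentoflavone
Product: 9 7''-O-prenylamentoflavone (target)
Conditions: NaOMe, MeOH–THF, 0 °C to rt; then aq. NH4Cl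
Reagents that add atoms: none
Why: Methoxide transesterification (Zemplén-type deacylation) of the two aryl pivalates should leave the allyl aryl ether and the flavone rings untouched, and it avoids the acid and the hydrogen that would harm the prenyl ether.

**Compound list**

1 | apigenin (5,7-dihydroxy-2-(4-hydroxyphenyl)-4H-chromen-4-one) | O=c1cc(-c2ccc(O)cc2)oc2cc(O)cc(O)c12 | starting material
2 | apigenin 7-O-pivalate (5-hydroxy-2-(4-hydroxyphenyl)-4-oxo-4H-chromen-7-yl 2,2-dimethylpropanoate) | CC(C)(C)C(=O)Oc1cc(O)c2c(=O)cc(-c3ccc(O)cc3)oc2c1 | intermediate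
3 | 5,7,4'-tri-O-benzylapigenin (5,7-bis(benzyloxy)-2-[4-(benzyloxy)phenyl]-4H-chromen-4-one) | O=c1cc(-c2ccc(OCc3ccccc3)cc2)oc2cc(OCc3ccccc3)cc(OCc3ccccc3)c12 | intermediate
4 | cyclohexadienone tautomer of 5 (ring B of unit 1 as a 2,4-dienone with sp3 C3' bonded to C8''; racemic at C3') | c1ccccc1COc1cc(OCc2ccccc2)c2c(=O)cc(-c3ccc(OCc4ccccc4)cc3)oc2c1C1C=C(c2cc(=O)c3c(O)cc(OC(=O)C(C)(C)C)cc3o2)C=CC1=O | intermediate (not isolated)
5 | 5'',7'',4'''-tri-O-benzyl-7-O-pivaloylamentoflavone (C3'–C8'' biflavone; free 5-OH and 4'-OH) | c1ccccc1COc1cc(OCc2ccccc2)c2c(=O)cc(-c3ccc(OCc4ccccc4)cc3)oc2c1-c1cc(-c2cc(=O)c3c(O)cc(OC(=O)C(C)(C)C)cc3o2)ccc1O | intermediate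
6 | 5'',7'',4'''-tri-O-benzyl-4',7-di-O-pivaloylamentoflavone (free 5-OH) | c1ccccc1COc1cc(OCc2ccccc2)c2c(=O)cc(-c3ccc(OCc4ccccc4)cc3)oc2c1-c1cc(-c2cc(=O)c3c(O)cc(OC(=O)C(C)(C)C)cc3o2)ccc1OC(=O)C(C)(C)C | intermediate
7 | 4',7-di-O-pivaloylamentoflavone (free 5-, 5''-, 7''- and 4'''-OH) | Oc1cc(O)c2c(=O)cc(-c3ccc(O)cc3)oc2c1-c1cc(-c2cc(=O)c3c(O)cc(OC(=O)C(C)(C)C)cc3o2)ccc1OC(=O)C(C)(C)C | intermediate
8 | 7''-O-prenyl-4',7-di-O-pivaloylamentoflavone | CC(C)=CCOc1cc(O)c2c(=O)cc(-c3ccc(O)cc3)oc2c1-c1cc(-c2cc(=O)c3c(O)cc(OC(=O)C(C)(C)C)cc3o2)ccc1OC(=O)C(C)(C)C | intermediate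
9 | 7''-O-prenylamentoflavone (CNP0152943.0) | CC(C)=CCOc1cc(O)c2c(=O)cc(-c3ccc(O)cc3)oc2c1-c1cc(-c2cc(=O)c3c(O)cc(O)cc3o2)ccc1O | target

**Count and risks**

Total step count: 7. Longest linear sequence: 6 steps (1 to 2 or 3, then steps 3 to 7).

Steps most likely to fail:

Step 3 (carries the label). The phenoxyl radical may be consumed by homo-coupling or by over-oxidation through attack at C1', the arene may react at C6 instead of C8, or ring A of 3 may be too weak a donor, so that the phenol decays unproductively. The fallback uses the established Suzuki–Miyaura route to this biaryl type; it sets out from 2 and 3 and comes back at 6, so that step 4 is not needed. Compound 2 is iodinated ortho to the 4'-OH (N-iodosuccinimide, TsOH cat., MeCN, 0 °C) to 3'-iodoapigenin 7-O-pivalate F1. This is capped (PivCl, Et3N, DMAP, CH2Cl2) to 3'-iodoapigenin 4',7-di-O-pivalate F2 and borylated (B2pin2, PdCl2(dppf), KOAc, dioxane, 80 °C) to apigenin 4',7-di-O-pivalate 3'-boronic acid pinacol ester F3. Compound 3 is iodinated at C8 (N-iodosuccinimide, CF3CO2H cat., CH2Cl2) to 8-iodo-5,7,4'-tri-O-benzylapigenin F4. Coupling of F3 with F4 (Pd(PPh3)4, K3PO4, DMF, 90 °C) should give 6.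

Step 6. The second non-chelated hydroxyl (4'''-OH) may be alkylated as well, or a pivaloyl group may migrate between phenoxides under the basic conditions. The fallback makes 7''-OH the only free hydroxyl before the prenyl group is introduced; it sets out from 7 and comes back at 9. Compound 7 is peracetylated (Ac2O, pyridine, DMAP) to 5,5'',7'',4'''-tetra-O-acetyl-4',7-di-O-pivaloylamentoflavone F5. The 7''-O-acetyl, the most labile ester of a flavone peracetate, is removed alone (PhSH, imidazole, N-methylpyrrolidone, 0 °C; the hindered 7-pivalate should resist) to give 5,5'',4'''-tri-O-acetyl-4',7-di-O-pivaloylamentoflavone F6. Mitsunobu etherification with 3-methylbut-2-en-1-ol (PPh3, DIAD, THF) under neutral conditions gives 5,5'',4'''-tri-O-acetyl-7''-O-prenyl-4',7-di-O-pivaloylamentoflavone F7. Global deacylation (NaOMe, MeOH–THF) then gives 9.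

Step 1. Acylation may also take place at the 4'-phenoxide, or twice, giving a mixture of mono- and dipivalates. The fallback masks O4' first; it sets out from 1 and comes back at 2. Compound 1 is converted with t-BuOK (2.0 equiv, DMF) into the 7,4'-dianion, whose more basic 4'-oxide is alkylated by BnBr (1.0 equiv) to give 4'-O-benzylapigenin F8. Pivaloylation of the now only non-chelated hydroxyl (PivCl, Et3N, CH2Cl2) gives 4'-O-benzylapigenin 7-O-pivalate F9, and hydrogenolysis (H2, 10% Pd/C, THF) returns 2.

**Further compounds**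

F1 | step 3 | 3'-iodoapigenin 7-O-pivalate | CC(C)(C)C(=O)Oc1cc(O)c2c(=O)cc(-c3ccc(O)c(I)c3)oc2c1
F2 | step 3 | 3'-iodoapigenin 4',7-di-O-pivalate | CC(C)(C)C(=O)Oc1cc(O)c2c(=O)cc(-c3ccc(OC(=O)C(C)(C)C)c(I)c3)oc2c1
F3 | step 3 | apigenin 4',7-di-O-pivalate 3'-boronic acid pinacol ester | CC(C)(C)C(=O)Oc1cc(O)c2c(=O)cc(-c3ccc(OC(=O)C(C)(C)C)c(B4OC(C)(C)C(C)(C)O4)c3)oc2c1
F4 | step 3 | 8-iodo-5,7,4'-tri-O-benzylapigenin | O=c1cc(-c2ccc(OCc3ccccc3)cc2)oc2c(I)c(OCc3ccccc3)cc(OCc3ccccc3)c12
F5 | step 6 | 5,5'',7'',4'''-tetra-O-acetyl-4',7-di-O-pivaloylamentoflavone | CC(=O)Oc1cc(OC(C)=O)c2c(=O)cc(-c3ccc(OC(C)=O)cc3)oc2c1-c1cc(-c2cc(=O)c3c(OC(C)=O)cc(OC(=O)C(C)(C)C)cc3o2)ccc1OC(=O)C(C)(C)C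
F6 | step 6 | 5,5'',4'''-tri-O-acetyl-4',7-di-O-pivaloylamentoflavone (free 7''-OH) | Oc1cc(OC(C)=O)c2c(=O)cc(-c3ccc(OC(C)=O)cc3)oc2c1-c1cc(-c2cc(=O)c3c(OC(C)=O)cc(OC(=O)C(C)(C)C)cc3o2)ccc1OC(=O)C(C)(C)C
F7 | step 6 | 5,5'',4'''-tri-O-acetyl-7''-O-prenyl-4',7-di-O-pivaloylamentoflavone | CC(C)=CCOc1cc(OC(C)=O)c2c(=O)cc(-c3ccc(OC(C)=O)cc3)oc2c1-c1cc(-c2cc(=O)c3c(OC(C)=O)cc(OC(=O)C(C)(C)C)cc3o2)ccc1OC(=O)C(C)(C)C
F8 | step 1 | 4'-O-benzylapigenin | O=c1cc(-c2ccc(OCc3ccccc3)cc2)oc2cc(O)cc(O)c12
F9 | step 1 | 4'-O-benzylapigenin 7-O-pivalate | CC(C)(C)C(=O)Oc1cc(O)c2c(=O)cc(-c3ccc(OCc4ccccc4)cc3)oc2c1
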